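common to all: starting material 0.29 M; free catalyst 0.8 mol%

| charge | partner | second substrate | remark | time |
|---|---|---|---|---|
| maple | 1.1 equiv | 0.50 equiv | the very flask that is asked about, followed so far |  |
| cedar | 2.2 equiv | 0.50 equiv | run made earlier |  |
| flask | 1.10 equiv | 0.500 equiv |  | 20 min |

| run | time / min | target / % |
|---|---|---|
| maple | 2.00 | 51.0 |
| maple | 5.00 | 52.3 |
| maple | 10.0 | 51.7 |
| maple | 15.0 | 52.5 |
| maple | 20.0 | 52.3 |
| cedar | 0.333 | 64.7 |
| cedar | 0.667 | 78.0 |
| cedar | 1.00 | 83.7 |
| cedar | 2.00 | 89.7 |
| cedar | 4.00 | 91.7 |

(readings scatter by 0.5 percentage points)

- ochre: at 20 min add partner, 50.0% of the amount charged, then wait 20 min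
- teal: at 20 min take out 90% of the target then present, then wait 20 min
- violet: change nothing and wait 20 min more
- blue: at 20 min add free catalyst, 100% of the amount charged, then wait 20 min

- target that was removed still counts
- the analysis behind the earlier runs scatters by 0.5 percentage points, standard deviation
- additions bring no volume worth counting

* target, in percent of the starting material first charged, at 20 min
* the option that brings most further target ("none" if no option brings more than 2 percentage points) (ochre / teal / violet / blue / none)
* target present, with what was taken out counted in, in percent of the starting material first charged, after ochre
* target present, with what was taken out counted in, in percent of the starting material first charged, after teal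

No rate constant is given for these flasks, so one has to be read from the runs, using the logarithmic conversion, ln of starting material charged over starting material remaining. The first rung is assumed: second substrate takes its own equivalents of partner at once. In the cedar run the logarithm climbs at 3.13 min⁻¹ up to the first reading, a half-life of 0.221 min for starting material. Between 1.00 min and 2.00 min it climbs at 0.459 min⁻¹, so the ratio of the two climbs in the cedar run is 6.82, larger than the ratio of 2.17 between reckoned partner at the start and at the last reading of that run. The reading taken here is that free catalyst dies, with the rate halving about every 0.482 min. The last rung, 20 min, is 41.5 such halvings.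

Replacing the falling partner by the mean of its start and end makes the step pseudo-first-order and defines the reach: final logarithmic conversion per equivalent of mean partner, 2.00 from cedar. The maple plateau, 52.2%, gives 2.18, which measures the error of the mean. The readings do not exclude an equilibrium, so this is a commitment. This reckoning keeps maple at 52.2% after ochre, teal and violet, while blue brings fresh reach to the reckoned 0.0780 equivalents of partner, worth 5.1 percentage points.

The forecast gave 52.2%, best ochre, 82% after ochre and 58% after teal, holding that “the system is at equilibrium”.

The flask gives 52.4%, best blue with 6.2 points against the reckoned 5.1 points, and 52.4% after ochre and 52.4% after teal.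

    starting material + partner + free catalyst → free catalyst + target (k = 67.0 M⁻² s⁻¹)
    second substrate + partner + free catalyst → free catalyst + second product (k = 260 M⁻² s⁻¹)
    free catalyst → spent catalyst (k = 0.0190 s⁻¹)

Free catalyst has a half-life of 0.61 min, close to the 0.64 min of starting material at 0.173 min, and far shorter than 20 min. At 20.0 min free catalyst in the flask stands at 0% of the catalyst charged, beside partner at 9.46% of its own charge. With 0.200 equiv of second substrate, the neighbour starts from 0.900 equivalents of partner, and the reach gives 67.4%. The neighbour flask gives 66.5% of target.

The runs come from a simulation from invented constants; scatter was added.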